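**Strategy.** The C2–C8 stereoheptad is mirror-symmetric about C5 (2,3-syn, 3,4-anti, 4,5-anti reflected in 5,6-anti, 6,7-anti, 7,8-syn), so the entire C1–C9 chain is built two-directionally as an achiral meso dialdehyde. The key step joins it to an achiral aryl ethyl ketone: a reagent-controlled boron aldol of the ketone's (Z)-enol diisopinocampheylborinate engages only one of the two enantiotopic formyl groups, forming C9–C10 and fixing at once the absolute configuration of all seven stereocentres; the two sacrificial aldol centres are erased on dehydration to the (E)-enone. Precursors: a Cs-symmetric tris-silylated nonanedial and a masked 2-amino-1,4-naphthoquinone bearing a propanoyl group at C5.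

Key step: step 15

Remark on numbering: chain atoms are numbered C1 (CO2H) to C11 (aryl C=O), ring atoms as in 1,4-naphthoquinone (C2 N, C5 acyl, C6 OH, C7 Me). ArP = 2-[(tert-butoxycarbonyl)amino]-1,4-dimethoxy-6-(methoxymethoxy)-7-methylnaphthalen-5-yl.

Assumption: Ipc2BOTf made from (−)-α-pinene is taken to send its (Z)-enolates to the aldehyde re face, in the same sense as the related allyl- and crotylboranes; if the sense is the reverse, the antipode is used and nothing else changes.

**Route**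

Step 1
Reactants: 1 methacrolein; 2 isopropenylmagnesium bromide
Product: 3 2,4-dimethylpenta-1,4-dien-3-ol
Conditions: THF, −78 → 0 °C; satd. aq. NH4Cl
Reagents that add atoms: none
Why: Grignard 1,2-addition of the vinylic reagent to the enal carbonyl should give the bis-allylic carbinol, which has no stereocentre because the carbinol carbon carries two identical isopropenyl groups.

Step 2
Reactants: 3 2,4-dimethylpenta-1,4-dien-3-ol
Product: 4 tert-butyl[(2,4-dimethylpenta-1,4-dien-3-yl)oxy]dimethylsilane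
Conditions: TBSCl, imidazole, DMF, rt
Reagents that add atoms: tert-butyldimethylsilyl chloride, CC(C)(C)[Si](C)(C)Cl
Why: Standard silylation of a secondary alcohol; the bulky, non-coordinating silyl ether is also the allylic substituent that steers step 3.

Step 3
Reactants: 4 tert-butyl[(2,4-dimethylpenta-1,4-dien-3-yl)oxy]dimethylsilane
Product: 6 meso-(2R,3s,4S)-3-[(tert-butyldimethylsilyl)oxy]-2,4-dimethylpentane-1,5-diol (anti,anti), via bis(9-BBN) trialkylborane 5 (not isolated)
Conditions: 9-BBN (2.5 equiv), THF, 0 °C → rt; then NaOH, 30% H2O2, 0 °C → rt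
Reagents that add atoms: hydrogen peroxide, OO
Why: Two-directional hydroboration–oxidation with acyclic 1,2-induction: each 1,1-disubstituted alkene should react through the conformer in which the allylic C–H eclipses the C=C, on the face anti to the carbon branch, giving the 1,2-anti relation at both new methyl centres (C4 and C6) and hence the meso anti,anti triad.

Step 4
Reactants: 6 meso anti,anti diol
Product: 7 meso-(2R,3r,4S)-3-[(tert-butyldimethylsilyl)oxy]-2,4-dimethylpentanedial
Conditions: (COCl)2, DMSO, CH2Cl2, −78 °C; Et3N, −78 → −20 °C; used crude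
Reagents that add atoms: none
Why: Swern oxidation of both primary alcohols; low temperature and immediate use should protect the epimerisable α-centres and the β-silyloxy group.

Step 5
Reactants: 7 meso dialdehyde; 8 (Z)-crotylboronic acid pinacol ester (2.5 equiv)
Product: 10 meso-6-[(tert-butyldimethylsilyl)oxy]-3,5,7,9-tetramethylundeca-1,10-diene-4,8-diol (3,4-syn, 4,5-anti, 5,6-anti, 6,7-anti, 7,8-anti, 8,9-syn), via bis(pinacol borate) 9 (not isolated)
Conditions: toluene (1 M), 4 Å MS, rt, 72 h; then N(CH2CH2OH)3, rt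
Reagents that add atoms: none
Why: Two-directional crotylboration through closed chair transition states: the (Z)-reagent gives the syn relation between each new methyl and hydroxyl, and (Z)-crotylboronates add anti-Felkin to α-methyl aldehydes (the Felkin chair has a syn-pentane clash between the reagent methyl and the α-methyl), so C2, C3, C7 and C8 should be set together, and because the formyl groups are enantiotopic the achiral reagent gives the meso product.

Step 6
Reactants: 10 meso diene diol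
Product: 11 meso-4,6,8-tris[(tert-butyldimethylsilyl)oxy]-3,5,7,9-tetramethylundeca-1,10-diene
Conditions: TBSOTf, 2,6-lutidine, CH2Cl2, −78 → 0 °C
Reagents that add atoms: tert-butyldimethylsilyl triflate, CC(C)(C)[Si](C)(C)OS(=O)(=O)C(F)(F)F
Why: Silyl triflate silylation of the two hindered secondary alcohols; no stereocentre is touched.

Step 7
Reactants: 11 meso tris-silyl diene
Product: 13 meso-(2R,3S,4S,5r,6R,7R,8S)-3,5,7-tris[(tert-butyldimethylsilyl)oxy]-2,4,6,8-tetramethylnonanedial, via bis-ozonide 12 (not isolated)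
Conditions: O3, CH2Cl2, −78 °C; then PPh3, −78 °C → rt; used without chromatography
Reagents that add atoms: ozone, [O-][O+]=O
Why: Ozonolysis with reductive work-up should convert both vinyl groups into formyl groups (C1 and C9) under neutral conditions that leave the α-methyl centres intact.

Step 8
Reactants: 14 3-methylbut-3-en-2-one
Product: 15 triisopropyl[(3-methylbuta-1,3-dien-2-yl)oxy]silane
Conditions: TIPSOTf, Et3N, CH2Cl2, 0 °C
Reagents that add atoms: triisopropylsilyl triflate, CC(C)[Si](C(C)C)(C(C)C)OS(=O)(=O)C(F)(F)F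
Why: Soft enolisation and O-silylation of the methyl ketone (only one enolisable side) gives the 2-silyloxydiene.

Step 9
Reactants: 15 silyloxydiene; 16 2,6-dibromo-1,4-benzoquinone
Product: 18 2-bromo-7-methyl-6-[(triisopropylsilyl)oxy]-5,8-dihydronaphthalene-1,4-dione, via Diels–Alder adduct 17 (not isolated)
Conditions: toluene, 0 °C → rt; then Et3N, rt
Reagents that add atoms: none
Why: Normal-demand Diels–Alder reaction followed by E1cB loss of HBr: the diene terminus next to the silyloxy carbon (largest HOMO coefficient) should bond to the hydrogen-bearing carbon of a bromo-alkene (β to the carbonyl not deactivated by vinylogous donation from bromine), which puts oxygen at C6, makes C5 peri to the C4 carbonyl and leaves the second bromine at C2.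

Step 10
Reactants: 18 dihydronaphthoquinone
Product: 20 [(6-bromo-5,8-dimethoxy-3-methylnaphthalen-2-yl)oxy]triisopropylsilane, via naphthalene-1,4-diol 19 (not isolated)
Conditions: K2CO3, MeI, acetone (degassed), reflux
Reagents that add atoms: iodomethane, CI
Why: Base-induced enolisation of the vinylogous C5/C8 methylene hydrogens should tautomerise the dihydroquinone to the naphthalene-1,4-diol (the silyl enol ether becoming an aryl silyl ether), which is trapped by Williamson O-methylation before re-oxidation.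

Step 11
Reactants: 20 aryl silyl ether
Product: 21 6-bromo-5,8-dimethoxy-3-methylnaphthalen-2-ol
Conditions: TBAF, THF, 0 °C; aq. NH4Cl
Reagents that add atoms: none
Why: Fluoride cleavage of the aryl silyl ether releases the only free phenol, needed to direct the acylation.

Step 12
Reactants: 21 naphthol; 22 propanoyl chloride
Product: 24 1-(6-bromo-2-hydroxy-5,8-dimethoxy-3-methylnaphthalen-1-yl)propan-1-one, via aryl propanoate 23 (not isolated)
Conditions: Et3N, CH2Cl2, 0 °C; solvent exchange; Sc(OTf)3 (10 mol %), toluene–MeNO2, 100 °C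
Reagents that add atoms: none
Why: O-Acylation followed by Lewis-acid Fries rearrangement should return the acyl group to C5, the α-position next to the phenol oxygen (the other ortho position, C7, carries the methyl group), and the mild triflate catalyst should spare the aryl methyl ethers.

Step 13
Reactants: 24 hydroxy ketone
Product: 25 1-[6-bromo-5,8-dimethoxy-2-(methoxymethoxy)-3-methylnaphthalen-1-yl]propan-1-one
Conditions: NaH (1.05 equiv), MOMCl, THF–DMF, 0 °C
Reagents that add atoms: chloromethyl methyl ether, COCCl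
Why: Williamson alkylation of the phenoxide (far more acidic than the ketone α-position) gives an acetal that does not migrate and survives steps 14–18.

Step 14
Reactants: 25 bromo ketone; 26 tert-butyl carbamate
Product: 27 tert-butyl N-[1,4-dimethoxy-6-(methoxymethoxy)-7-methyl-5-propanoylnaphthalen-2-yl]carbamate (ArP–CO–Et)
Conditions: Pd2(dba)3 (2 mol %), XPhos (8 mol %), Cs2CO3, 1,4-dioxane, 100 °C
Reagents that add atoms: none
Why: Buchwald–Hartwig amidation of the aryl bromide; the carbonate base is too weak for ketone α-arylation, and the site of nitrogen is fixed by the bromine placed in step 9.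

Step 15
Reactants: 27 ArP–CO–Et (1.15 equiv); 13 meso C1–C9 dialdehyde (1.0 equiv)
Product: 30 (2R,3S,4S,5S,6S,7S,8R,9S,10R)-11-ArP-9-hydroxy-2,4,6,8,10-pentamethyl-11-oxo-3,5,7-tris[(tert-butyldimethylsilyl)oxy]undecanal, via (Z)-enol borinate 28 (not isolated), via boron aldolate 29 (not isolated)
Conditions: (+)-Ipc2BOTf [from (−)-α-pinene], i-Pr2NEt, CH2Cl2, −78 → 0 °C; add 13, −78 → −20 °C, 16 h; pH 7 buffer, MeOH, H2O2, 0 °C
Reagents that add atoms: none
Why: Soft enolisation of the aryl ethyl ketone gives the (Z)-enol borinate, which adds to an aldehyde through a closed Zimmerman–Traxler chair; this is a reagent-controlled diisopinocampheylboron aldol used as an enantiotopic-group-selective addition to a meso dialdehyde, the terminus differentiation of two-directional chain synthesis. No ring is closed; the C9–C10 bond formed is the bond that joins chain and arene. The (Z)-geometry sets the 9,10-syn relation and the Ipc ligands select the aldehyde re face, so C9 (S) and C10 (R) are reagent-controlled, and both are sacrificial and disappear in step 16. The selectivity that matters is between the two formyl groups: a (Z)-enolate prefers the anti-Felkin face of an α-methyl aldehyde (the Felkin chair has a syn-pentane contact between the enolate methyl and the α-methyl), and only at the C9 terminus is that face the re face, so this end reacts in a matched, fast aldol while the mirror-image C1 end is mismatched and slow. Because the termini are eight bonds apart and react independently, the minor wrong-end mono-adduct still carries a matched formyl group and is drained to the bis-aldol, which should raise the enantiomeric purity of 30 at a modest cost in yield. Over-addition is limited by stoichiometry, and the silyl ethers, carbamate, MOM acetal and aryl methyl ethers are inert to the borinate.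

Step 16
Reactants: 30 aldol adduct
Product: 31 (2R,3S,4S,5S,6S,7S,8R,9E)-11-ArP-2,4,6,8,10-pentamethyl-11-oxo-3,5,7-tris[(tert-butyldimethylsilyl)oxy]undec-9-enal
Conditions: Martin sulfurane (1.5 equiv), CH2Cl2, 0 °C → rt
Reagents that add atoms: none
Why: Neutral dehydration of the β-hydroxy ketone (the remote α-methyl aldehyde is not exposed to base); anti-periplanar loss of the C10 hydrogen and the activated C9 oxygen from the 9,10-syn aldol, or E1cB loss, should give the conjugated (E)-enone with the aroyl group trans to the chain.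

Step 17
Reactants: 31 enone aldehyde
Product: 32 (2R,3S,4S,5S,6S,7S,8R,9E)-11-ArP-2,4,6,8,10-pentamethyl-11-oxo-3,5,7-tris[(tert-butyldimethylsilyl)oxy]undec-9-enoic acid
Conditions: NaClO2, NaH2PO4, 2-methyl-2-butene (excess), t-BuOH–H2O, 0 °C → rt
Reagents that add atoms: sodium chlorite, [Na+].[O-]Cl=O
Why: Pinnick oxidation converts the aldehyde to the acid at pH 3–4 without epimerisation at C2; the alkene scavenger removes HOCl and so protects the electron-rich arene and the enone.

Step 18
Reactants: 32 acid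
Product: 33 (2R,3S,4S,5S,6S,7S,8R,9E)-11-{2-[(tert-butoxycarbonyl)amino]-6-(methoxymethoxy)-7-methyl-1,4-dioxo-1,4-dihydronaphthalen-5-yl}-2,4,6,8,10-pentamethyl-11-oxo-3,5,7-tris[(tert-butyldimethylsilyl)oxy]undec-9-enoic acid
Conditions: (NH4)2Ce(NO3)6 (2.5 equiv), MeCN–H2O, 0 °C, 15 min
Reagents that add atoms: water, O
Why: Oxidative demethylation of the p-dimethoxy ring (single-electron oxidation, addition of water at the ipso carbons, loss of methanol) should give the 1,4-quinone; the acylated ring is less electron-rich and is left alone.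

Step 19
Reactants: 33 protected quinone
Product: 34 (2R,3S,4S,5S,6S,7S,8R,9E)-11-(2-amino-6-hydroxy-7-methyl-1,4-dioxo-1,4-dihydronaphthalen-5-yl)-2,4,6,8,10-pentamethyl-11-oxo-3,5,7-tris[(tert-butyldimethylsilyl)oxy]undec-9-enoic acid
Conditions: TFA–CH2Cl2 (1:4), 0 °C → rt; aqueous work-up
Reagents that add atoms: none
Why: Acidolysis removes the Boc group and the aryl MOM acetal while the three hindered secondary silyl ethers stay on, so no free hydroxyl meets acid together with the carboxylic acid and lactonisation is avoided.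

Step 20
Reactants: 34 tris-silyl ether
Product: 35 (2R,3S,4S,5S,6S,7S,8R,9E)-11-(2-amino-6-hydroxy-7-methyl-1,4-dioxo-1,4-dihydronaphthalen-5-yl)-3,5,7-trihydroxy-2,4,6,8,10-pentamethyl-11-oxoundec-9-enoic acid (CNP0287228.1)
Conditions: HF·pyridine, pyridine, THF, 0 °C → rt
Reagents that add atoms: none
Why: Buffered fluoride cleavage of the three silyl ethers should release the triol acid under nearly neutral conditions, without lactonisation, oxa-Michael addition or epimerisation.

**Compound list**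

1 | methacrolein | C=C(C)C=O | starting material
2 | isopropenylmagnesium bromide | C=C(C)[Mg]Br | starting material
3 | 2,4-dimethylpenta-1,4-dien-3-ol | C=C(C)C(O)C(C)=C | intermediate
4 | tert-butyl[(2,4-dimethylpenta-1,4-dien-3-yl)oxy]dimethylsilane | C=C(C)C(O[Si](C)(C)C(C)(C)C)C(C)=C | intermediate
5 | meso anti,anti 1,5-bis(9-borabicyclo[3.3.1]nonan-9-yl)-3-(TBS-oxy)-2,4-dimethylpentane | B1(C[C@H](C)[C@H](O[Si](C)(C)C(C)(C)C)[C@H](C)CB2C3CCCC2CCC3)C2CCCC1CCC2 | intermediate (not isolated)
6 | meso-(2R,3s,4S)-3-[(tert-butyldimethylsilyl)oxy]-2,4-dimethylpentane-1,5-diol | OC[C@H](C)[C@H](O[Si](C)(C)C(C)(C)C)[C@H](C)CO | intermediate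
7 | meso-(2R,3r,4S)-3-[(tert-butyldimethylsilyl)oxy]-2,4-dimethylpentanedial | O=C[C@H](C)[C@H](O[Si](C)(C)C(C)(C)C)[C@H](C)C=O | intermediate
8 | (Z)-crotylboronic acid pinacol ester | C/C=C\CB1OC(C)(C)C(C)(C)O1 | starting material
9 | bis(pinacol borate) of 10 | C=C[C@@H](C)[C@H](OB1OC(C)(C)C(C)(C)O1)[C@H](C)[C@H](O[Si](C)(C)C(C)(C)C)[C@H](C)[C@H](OB1OC(C)(C)C(C)(C)O1)[C@@H](C)C=C | intermediate (not isolated)
10 | meso-6-[(tert-butyldimethylsilyl)oxy]-3,5,7,9-tetramethylundeca-1,10-diene-4,8-diol | C=C[C@@H](C)[C@H](O)[C@H](C)[C@H](O[Si](C)(C)C(C)(C)C)[C@H](C)[C@H](O)[C@@H](C)C=C | intermediate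
11 | meso-4,6,8-tris[(tert-butyldimethylsilyl)oxy]-3,5,7,9-tetramethylundeca-1,10-diene | C=C[C@@H](C)[C@H](O[Si](C)(C)C(C)(C)C)[C@H](C)[C@H](O[Si](C)(C)C(C)(C)C)[C@H](C)[C@H](O[Si](C)(C)C(C)(C)C)[C@@H](C)C=C | intermediate
12 | bis(1,2,4-trioxolane) of 11 | O1COC(O1)[C@@H](C)[C@H](O[Si](C)(C)C(C)(C)C)[C@H](C)[C@H](O[Si](C)(C)C(C)(C)C)[C@H](C)[C@H](O[Si](C)(C)C(C)(C)C)[C@@H](C)C1OCOO1 | intermediate (not isolated)
13 | meso-(2R,3S,4S,5r,6R,7R,8S)-3,5,7-tris[(tert-butyldimethylsilyl)oxy]-2,4,6,8-tetramethylnonanedial | O=C[C@@H](C)[C@H](O[Si](C)(C)C(C)(C)C)[C@H](C)[C@H](O[Si](C)(C)C(C)(C)C)[C@H](C)[C@H](O[Si](C)(C)C(C)(C)C)[C@@H](C)C=O | intermediate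
14 | 3-methylbut-3-en-2-one | CC(=O)C(C)=C | starting material
15 | triisopropyl[(3-methylbuta-1,3-dien-2-yl)oxy]silane | C=C(C)C(=C)O[Si](C(C)C)(C(C)C)C(C)C | intermediate
16 | 2,6-dibromo-1,4-benzoquinone | O=C1C=C(Br)C(=O)C(Br)=C1 | starting material
17 | rac-cis-2,8a-dibromo-7-methyl-6-[(triisopropylsilyl)oxy]-4a,5,8,8a-tetrahydronaphthalene-1,4-dione | O=C1C=C(Br)C(=O)C2(Br)CC(C)=C(O[Si](C(C)C)(C(C)C)C(C)C)CC12 | intermediate (not isolated)
18 | 2-bromo-7-methyl-6-[(triisopropylsilyl)oxy]-5,8-dihydronaphthalene-1,4-dione | O=C1C=C(Br)C(=O)C2=C1CC(O[Si](C(C)C)(C(C)C)C(C)C)=C(C)C2 | intermediate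
19 | 2-bromo-7-methyl-6-[(triisopropylsilyl)oxy]naphthalene-1,4-diol | Oc1cc(Br)c(O)c2cc(C)c(O[Si](C(C)C)(C(C)C)C(C)C)cc12 | intermediate (not isolated)
20 | [(6-bromo-5,8-dimethoxy-3-methylnaphthalen-2-yl)oxy]triisopropylsilane | COc1cc(Br)c(OC)c2cc(C)c(O[Si](C(C)C)(C(C)C)C(C)C)cc12 | intermediate
21 | 6-bromo-5,8-dimethoxy-3-methylnaphthalen-2-ol | COc1cc(Br)c(OC)c2cc(C)c(O)cc12 | intermediate
22 | propanoyl chloride | CCC(Cl)=O | starting material
23 | 6-bromo-5,8-dimethoxy-3-methylnaphthalen-2-yl propanoate | CCC(=O)Oc1cc2c(OC)cc(Br)c(OC)c2cc1C | intermediate (not isolated)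
24 | 1-(6-bromo-2-hydroxy-5,8-dimethoxy-3-methylnaphthalen-1-yl)propan-1-one | CCC(=O)c1c(O)c(C)cc2c(OC)c(Br)cc(OC)c12 | intermediate
25 | 1-[6-bromo-5,8-dimethoxy-2-(methoxymethoxy)-3-methylnaphthalen-1-yl]propan-1-one | CCC(=O)c1c(OCOC)c(C)cc2c(OC)c(Br)cc(OC)c12 | intermediate
26 | tert-butyl carbamate | CC(C)(C)OC(N)=O | starting material
27 | tert-butyl N-[1,4-dimethoxy-6-(methoxymethoxy)-7-methyl-5-propanoylnaphthalen-2-yl]carbamate | CCC(=O)c1c(OCOC)c(C)cc2c(OC)c(NC(=O)OC(C)(C)C)cc(OC)c12 | intermediate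
28 | (Z)-enol diisopinocampheylborinate of 27 | C/C=C(\OB([C@H]1C[C@H]2C[C@H](C2(C)C)[C@@H]1C)[C@H]1C[C@H]2C[C@H](C2(C)C)[C@@H]1C)c1c(OCOC)c(C)cc2c(OC)c(NC(=O)OC(C)(C)C)cc(OC)c12 | intermediate (not isolated)
29 | C9-O-diisopinocampheylboron aldolate of 30 | O=C(c1c(OCOC)c(C)cc2c(OC)c(NC(=O)OC(C)(C)C)cc(OC)c12)[C@H](C)[C@@H](OB([C@H]1C[C@H]2C[C@H](C2(C)C)[C@@H]1C)[C@H]1C[C@H]2C[C@H](C2(C)C)[C@@H]1C)[C@@H](C)[C@H](O[Si](C)(C)C(C)(C)C)[C@H](C)[C@H](O[Si](C)(C)C(C)(C)C)[C@H](C)[C@H](O[Si](C)(C)C(C)(C)C)[C@@H](C)C=O | intermediate (not isolated)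
30 | (2R,3S,4S,5S,6S,7S,8R,9S,10R)-11-ArP-9-hydroxy-2,4,6,8,10-pentamethyl-11-oxo-3,5,7-tris(TBS-oxy)undecanal | O=C(c1c(OCOC)c(C)cc2c(OC)c(NC(=O)OC(C)(C)C)cc(OC)c12)[C@H](C)[C@@H](O)[C@@H](C)[C@H](O[Si](C)(C)C(C)(C)C)[C@H](C)[C@H](O[Si](C)(C)C(C)(C)C)[C@H](C)[C@H](O[Si](C)(C)C(C)(C)C)[C@@H](C)C=O | intermediate
31 | (2R,3S,4S,5S,6S,7S,8R,9E)-11-ArP-2,4,6,8,10-pentamethyl-11-oxo-3,5,7-tris(TBS-oxy)undec-9-enal | C/C(=C\[C@@H](C)[C@H](O[Si](C)(C)C(C)(C)C)[C@H](C)[C@H](O[Si](C)(C)C(C)(C)C)[C@H](C)[C@H](O[Si](C)(C)C(C)(C)C)[C@@H](C)C=O)C(=O)c1c(OCOC)c(C)cc2c(OC)c(NC(=O)OC(C)(C)C)cc(OC)c12 | intermediate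
32 | (2R,3S,4S,5S,6S,7S,8R,9E)-11-ArP-2,4,6,8,10-pentamethyl-11-oxo-3,5,7-tris(TBS-oxy)undec-9-enoic acid | C/C(=C\[C@@H](C)[C@H](O[Si](C)(C)C(C)(C)C)[C@H](C)[C@H](O[Si](C)(C)C(C)(C)C)[C@H](C)[C@H](O[Si](C)(C)C(C)(C)C)[C@@H](C)C(=O)O)C(=O)c1c(OCOC)c(C)cc2c(OC)c(NC(=O)OC(C)(C)C)cc(OC)c12 | intermediate
33 | N-Boc, O-MOM, tris-TBS derivative of the target (2-Boc-amino-6-MOM-oxy-1,4-naphthoquinone) | C/C(=C\[C@@H](C)[C@H](O[Si](C)(C)C(C)(C)C)[C@H](C)[C@H](O[Si](C)(C)C(C)(C)C)[C@H](C)[C@H](O[Si](C)(C)C(C)(C)C)[C@@H](C)C(=O)O)C(=O)c1c(OCOC)c(C)cc2c1C(=O)C=C(NC(=O)OC(C)(C)C)C2=O | intermediate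
34 | 3,5,7-tris-O-TBS ether of the target | C/C(=C\[C@@H](C)[C@H](O[Si](C)(C)C(C)(C)C)[C@H](C)[C@H](O[Si](C)(C)C(C)(C)C)[C@H](C)[C@H](O[Si](C)(C)C(C)(C)C)[C@@H](C)C(=O)O)C(=O)c1c(O)c(C)cc2c1C(=O)C=C(N)C2=O | intermediate
35 | (2R,3S,4S,5S,6S,7S,8R,9E)-11-(2-amino-6-hydroxy-7-methyl-1,4-dioxo-1,4-dihydronaphthalen-5-yl)-3,5,7-trihydroxy-2,4,6,8,10-pentamethyl-11-oxoundec-9-enoic acid | C/C(=C\[C@@H](C)[C@H](O)[C@H](C)[C@H](O)[C@H](C)[C@H](O)[C@@H](C)C(=O)O)C(=O)c1c(O)c(C)cc2c1C(=O)C=C(N)C2=O | target

**Step count.** Total: 20 steps. Longest linear sequence: 13 steps (steps 1–7 then 15–20; the arene branch, steps 8–14 then 15–20, is equally long).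

**Steps most likely to fail**

1. Step 15. The rate difference between the matched and mismatched formyl groups may be too small with this hindered, twisted aryl enolate, or enolisation may be sluggish, so that 30 forms in low enantiomeric purity or low conversion. Fallback, setting out from 13: reduce both formyl groups (NaBH4) to the meso 1,9-diol F1. Desymmetrise it by lipase-catalysed monoacetylation (Pseudomonas lipase, vinyl acetate; the enzyme is chosen by screening for the one that leaves the pro-C9 hydroxyl free) to the monoacetate F2. Oxidise the free alcohol (Dess–Martin) to the aldehyde F3. Add the achiral (Z)-dibutylboron enolate of 27, which gives the β-hydroxy ketone F4 (configuration at C9/C10 is irrelevant), and dehydrate with Martin sulfurane to the enone acetate F5. Methanolysis of the acetate (K2CO3, MeOH, 0 °C) gives the enone alcohol F6, and Dess–Martin oxidation returns to the route at 31.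

2. Step 5. Anti-Felkin facial selectivity under substrate control may be insufficient, and any loss is compounded over two additions, giving hard-to-separate diastereomers. Fallback, setting out from 7: add one equivalent of Brown's (Z)-crotyldiisopinocampheylborane (either antipode, −78 °C), which reacts only at the terminus where reagent and substrate preferences coincide, and isolate the mono-adduct as the lactol F7 (one enantiomer shown; either serves). The antipodal reagent then adds to the ring-opened hydroxy aldehyde, again in a matched sense, and oxidative work-up returns to the route at 10.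

3. Step 12. The acyl group may not return cleanly to C5: loss of the acyl group back to 21, acylation elsewhere on the electron-rich ring, or Lewis-acid cleavage of the peri methyl ether are all possible. Fallback, setting out from 21: magnesium-mediated ortho-formylation (MgCl2, Et3N, paraformaldehyde, MeCN, reflux), which is specific for the free ortho position C5, gives the hydroxy aldehyde F8. MOM protection (NaH, MOMCl) gives the aldehyde F9, addition of EtMgBr gives the racemic carbinol F10, and Dess–Martin oxidation returns to the route at 25.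

**Further compounds**

F1 | step 15 | meso 3,5,7-tris(TBS-oxy)-2,4,6,8-tetramethylnonane-1,9-diol | OC[C@@H](C)[C@H](O[Si](C)(C)C(C)(C)C)[C@H](C)[C@H](O[Si](C)(C)C(C)(C)C)[C@H](C)[C@H](O[Si](C)(C)C(C)(C)C)[C@@H](C)CO
F2 | step 15 | C1-monoacetate of F1 (C9 hydroxyl free) | OC[C@@H](C)[C@H](O[Si](C)(C)C(C)(C)C)[C@H](C)[C@H](O[Si](C)(C)C(C)(C)C)[C@H](C)[C@H](O[Si](C)(C)C(C)(C)C)[C@@H](C)COC(C)=O
F3 | step 15 | C9 aldehyde, C1 acetate | O=C[C@@H](C)[C@H](O[Si](C)(C)C(C)(C)C)[C@H](C)[C@H](O[Si](C)(C)C(C)(C)C)[C@H](C)[C@H](O[Si](C)(C)C(C)(C)C)[C@@H](C)COC(C)=O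
F4 | step 15 | 11-ArP-9-hydroxy-11-oxo C1 acetate (mixture at C9/C10) | O=C(c1c(OCOC)c(C)cc2c(OC)c(NC(=O)OC(C)(C)C)cc(OC)c12)C(C)C(O)[C@@H](C)[C@H](O[Si](C)(C)C(C)(C)C)[C@H](C)[C@H](O[Si](C)(C)C(C)(C)C)[C@H](C)[C@H](O[Si](C)(C)C(C)(C)C)[C@@H](C)COC(C)=O
F5 | step 15 | (E)-enone C1 acetate | C/C(=C\[C@@H](C)[C@H](O[Si](C)(C)C(C)(C)C)[C@H](C)[C@H](O[Si](C)(C)C(C)(C)C)[C@H](C)[C@H](O[Si](C)(C)C(C)(C)C)[C@@H](C)COC(C)=O)C(=O)c1c(OCOC)c(C)cc2c(OC)c(NC(=O)OC(C)(C)C)cc(OC)c12
F6 | step 15 | (E)-enone C1 alcohol | C/C(=C\[C@@H](C)[C@H](O[Si](C)(C)C(C)(C)C)[C@H](C)[C@H](O[Si](C)(C)C(C)(C)C)[C@H](C)[C@H](O[Si](C)(C)C(C)(C)C)[C@@H](C)CO)C(=O)c1c(OCOC)c(C)cc2c(OC)c(NC(=O)OC(C)(C)C)cc(OC)c12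
F7 | step 5 | 6-(but-3-en-2-yl)-4-(TBS-oxy)-3,5-dimethyltetrahydropyran-2-ol (lactol of the mono-adduct) | C=C[C@@H](C)[C@@H]1OC(O)[C@@H](C)[C@@H](O[Si](C)(C)C(C)(C)C)[C@H]1C
F8 | step 12 | 6-bromo-2-hydroxy-5,8-dimethoxy-3-methylnaphthalene-1-carbaldehyde | O=Cc1c(O)c(C)cc2c(OC)c(Br)cc(OC)c12
F9 | step 12 | 6-bromo-5,8-dimethoxy-2-(methoxymethoxy)-3-methylnaphthalene-1-carbaldehyde | O=Cc1c(OCOC)c(C)cc2c(OC)c(Br)cc(OC)c12
F10 | step 12 | rac-1-[6-bromo-5,8-dimethoxy-2-(methoxymethoxy)-3-methylnaphthalen-1-yl]propan-1-ol | CCC(O)c1c(OCOC)c(C)cc2c(OC)c(Br)cc(OC)c12
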